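Ring B is assembled around an oxygen that ring A already carries, so the hindered diaryl ether bond is never made by coupling. Ring B bears OMe at C3, OH at C4, the O–ring A link at C5 and the lactone-bearing CH2 at C1. This is the pattern of a 2,6-dioxygenated 4-alkylphenol. C3–C4–C5 therefore map onto a 1-aryloxy-3-methoxyacetone, and C2–C1–C6 onto a 2-alkyl-3-(dimethylamino)acrolein. One base-mediated [3+3] condensation forges C2–C3 and C5–C6, closes the benzene ring and leaves the C4 hydroxyl free. Both partners derive from a single (S)-β-veratryl-γ-butyrolactone. Its centre is set by an Evans alkylation and directs each α-substituent trans.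

Key step: step 13

Remark on the chemistry: all four stereocentres of the given SMILES are S, so each half is the mirror image of natural (−)-arctigenin. The natural product is therefore no feedstock, and the (R)-configured auxiliary is used. Ring A is the guaiacyl ring bearing the ether oxygen; ring B is the trioxygenated ring, numbered from its CH2-bearing carbon C1.

Step 1
Reactants: 1 3-(3,4-dimethoxyphenyl)propanoic acid; 2 (R)-4-benzyl-1,3-oxazolidin-2-one
Product: 3 (4R)-4-benzyl-3-[3-(3,4-dimethoxyphenyl)propanoyl]-1,3-oxazolidin-2-one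
Conditions: DCC, DMAP (cat.), CH2Cl2, 0 °C → rt
Reagents that add atoms: none
Why: Steglich-type carbodiimide/DMAP N-acylation of an oxazolidinone by an unhindered aliphatic acid is established chemistry and touches no stereocentre.

Step 2
Reactants: 3 N-acyl oxazolidinone; 4 tert-butyl bromoacetate
Product: 5 tert-butyl (3S)-4-[(4R)-4-benzyl-2-oxo-1,3-oxazolidin-3-yl]-3-(3,4-dimethoxybenzyl)-4-oxobutanoate
Conditions: NaN(SiMe3)2, THF, −78 → −40 °C
Reagents that add atoms: none
Why: Evans asymmetric alkylation: the chelated Z-sodium enolate is shielded on one face by the C4 benzyl group of the (R)-auxiliary, so the bromoacetate enters from the opposite face and sets the S centre that becomes Cβ of both lactones.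

Step 3
Reactants: 5 alkylated imide
Product: 7 (4S)-4-(3,4-dimethoxybenzyl)dihydrofuran-2(3H)-one, via hydroxy ester 6 (not isolated)
Conditions: LiBH4, MeOH (1 equiv), THF, 0 °C; then crude 6, p-TsOH·H2O (cat.), toluene, 80 °C
Reagents that add atoms: none
Why: Hydride removal of an Evans auxiliary followed by acid lactonisation: LiBH4 attacks the activated exocyclic imide carbonyl much faster than the hindered tert-butyl ester, and the γ-hydroxy ester then cyclises with loss of isobutene and water without touching the non-epimerisable stereocentre.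

Step 4
Reactants: 8 4-(benzyloxy)-3-methoxybenzyl alcohol
Product: 9 4-(benzyloxy)-3-methoxybenzyl bromide
Conditions: PBr3, Et2O, 0 °C (used at once)
Reagents that add atoms: phosphorus tribromide, BrP(Br)Br
Why: Standard conversion of an electron-rich benzylic alcohol into its bromide with PBr3 (SN2 on the phosphite ester), the labile product being carried on without storage.

Step 5
Reactants: 7 (S)-lactone; 9 benzylic bromide
Product: 10 (3S,4S)-3-[4-(benzyloxy)-3-methoxybenzyl]-4-(3,4-dimethoxybenzyl)dihydrofuran-2(3H)-one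
Conditions: LiN(SiMe3)2, THF, −78 → −20 °C
Reagents that add atoms: none
Why: Substrate-controlled alkylation of a β-substituted γ-butyrolactone lithium enolate, the classical entry to dibenzylbutyrolactone lignans: the bromide approaches anti to the Cβ veratryl group and sets Cα as S (trans).

Step 6
Reactants: 10 benzyl ether
Product: 11 (3S,4S)-4-(3,4-dimethoxybenzyl)-3-(4-hydroxy-3-methoxybenzyl)dihydrofuran-2(3H)-one (ent-arctigenin)
Conditions: H2 (1 atm), 10% Pd/C, EtOAc–EtOH, rt
Reagents that add atoms: none
Why: Catalytic hydrogenolysis of a benzyl aryl ether leaves the lactone, the methyl ethers and both stereocentres untouched.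

Step 7
Reactants: 11 ent-arctigenin; 12 glycidyl methyl ether (racemic)
Product: 13 (3S,4S)-4-(3,4-dimethoxybenzyl)-3-[4-(2-hydroxy-3-methoxypropoxy)-3-methoxybenzyl]dihydrofuran-2(3H)-one (both carbinol epimers)
Conditions: K2CO3 (0.2 equiv), DMF, 80 °C
Reagents that add atoms: none
Why: Base-catalysed SN2 opening of a terminal epoxide by a phenoxide at the unsubstituted carbon; racemic 12 suffices because the new carbinol centre, formed as both epimers, is erased in step 8.

Step 8
Reactants: 13 secondary alcohol
Product: 14 (3S,4S)-4-(3,4-dimethoxybenzyl)-3-[3-methoxy-4-(3-methoxy-2-oxopropoxy)benzyl]dihydrofuran-2(3H)-one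
Conditions: Dess–Martin periodinane, CH2Cl2, rt
Reagents that add atoms: none
Why: Dess–Martin oxidation of a secondary alcohol runs under non-basic conditions, mild enough for the lactone α-centre and for the base-sensitive α,α'-dioxygenated ketone.

Step 9
Reactants: 7 (S)-lactone; 15 allyl bromide
Product: 16 (3S,4S)-3-allyl-4-(3,4-dimethoxybenzyl)dihydrofuran-2(3H)-one
Conditions: LiN(SiMe3)2, THF, −78 °C
Reagents that add atoms: none
Why: The same substrate-controlled lactone enolate alkylation as in step 5, allyl bromide entering anti to the Cβ substituent to set Cα as S (trans).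

Step 10
Reactants: 16 allyl lactone
Product: 18 (3S,4S)-4-(3,4-dimethoxybenzyl)-3-(3-hydroxypropyl)dihydrofuran-2(3H)-one, via B-alkyl-9-BBN adduct 17 (not isolated)
Conditions: 9-BBN, THF, 0 °C → rt; then NaBO3·4H2O, THF–H2O, rt
Reagents that add atoms: NaBO3·4H2O (source of the hydroxyl oxygen), [Na+].[Na+].O[B-]1(O)OO[B-](O)(O)OO1; 9-BBN (its boron cage stays in 17 only), B1C2CCCC1CCC2
Why: Brown hydroboration–oxidation: 9-BBN adds anti-Markovnikov to the terminal alkene and ignores the lactone, and perborate oxidises the C–B bond near neutral pH so that the lactone stays closed.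

Step 11
Reactants: 18 primary alcohol
Product: 19 3-[(3S,4S)-4-(3,4-dimethoxybenzyl)-2-oxotetrahydrofuran-3-yl]propanal
Conditions: Dess–Martin periodinane, CH2Cl2, rt
Reagents that add atoms: none
Why: Dess–Martin oxidation stops at the aldehyde and is non-basic, so neither the aldehyde nor Cα is enolised.

Step 12
Reactants: 19 aldehyde; 20 tert-butoxybis(dimethylamino)methane (Bredereck's reagent)
Product: 21 (E)-3-(dimethylamino)-2-{[(3S,4S)-4-(3,4-dimethoxybenzyl)-2-oxotetrahydrofuran-3-yl]methyl}prop-2-enal
Conditions: 20 (1.5 equiv), toluene, 60 °C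
Reagents that add atoms: none
Why: Aminomethylenation of a CH-acidic carbonyl compound with Bredereck's reagent: thermal ionisation supplies tert-butoxide and a formamidinium ion, the aldehyde enolate is C-formylated and loss of dimethylamine gives the E push–pull enaminal, whereas the lactone α-carbon with its single hydrogen cannot end as an enamine.

Step 13
Reactants: 14 aryloxy(methoxy)acetone; 21 aminoacrolein
Product: 23 target CNP0183104.1 (4-O-5' diaryl ether of two (3S,4S)-arctigenin units), via open-chain keto-enal 22 (not isolated)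
Conditions: KOt-Bu (2.5 equiv), THF–t-BuOH, Ar stream, slow addition of 14 to 21 (1.2 equiv) and base at 0 °C, then 55 °C; 1 M HCl, THF, rt
Reagents that add atoms: none
Why: The potassium enolate of 14, formed at the more acidic aryloxymethylene carbon (future C5), adds to the aminomethylene carbon of the vinylogous formamide 21 and expels dimethylamine (C5–C6 bond) to give 22 as a delocalised dienolate, after which proton shuttling through t-BuOH exposes the enolate at the methoxymethylene carbon (future C3), which attacks the formyl carbon (C2–C3 bond). Ring B closes in this second event as a 6-(enolendo)-exo-trig aldol, made possible by easy E/Z equilibration of the C1=C6 bond within the delocalised anion, and loss of water gives a 6H-cyclohexa-2,4-dienone that tautomerises irreversibly to the phenoxide, so the ketone oxygen becomes the C4 hydroxyl. The closest known reaction types are the base-mediated [3+3] phenol synthesis from 1,3-disubstituted acetones and malonaldehyde or vinamidinium three-carbon units, the addition–elimination of potassium ketone enolates on β-aminoenones, and the conversion of 2-alkylpyrylium pseudobases into phenols. No stereocentre is created, and the four existing ones are safe because Cβ is not acidic and Cα equilibrates toward the favoured trans lactone. Regiocontrol is not required since both termini of the C2–C1–C6 unit end as ring CH groups; the chemoselectivity that is required, ketone enolisation over lactone enolisation and cross- over self-condensation, rests on the two α-oxygen substituents that acidify 14, on the lack of an enolisable position in the reacting part of 21 and on the slow addition of 14. The closing acid wash re-forms any lactone opened by the hydroxide that the condensation liberates.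

Compound list
1 | 3-(3,4-dimethoxyphenyl)propanoic acid | COc1ccc(CCC(=O)O)cc1OC | starting material
2 | (R)-4-benzyl-1,3-oxazolidin-2-one | O=C1N[C@H](Cc2ccccc2)CO1 | starting material
3 | (4R)-4-benzyl-3-[3-(3,4-dimethoxyphenyl)propanoyl]-1,3-oxazolidin-2-one | COc1ccc(CCC(=O)N2[C@H](Cc3ccccc3)COC2=O)cc1OC | intermediate
4 | tert-butyl bromoacetate | CC(C)(C)OC(=O)CBr | starting material
5 | tert-butyl (3S)-4-[(4R)-4-benzyl-2-oxo-1,3-oxazolidin-3-yl]-3-(3,4-dimethoxybenzyl)-4-oxobutanoate | COc1ccc(C[C@@H](CC(=O)OC(C)(C)C)C(=O)N2[C@H](Cc3ccccc3)COC2=O)cc1OC | intermediate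
6 | tert-butyl (3S)-4-(3,4-dimethoxyphenyl)-3-(hydroxymethyl)butanoate (not isolated) | COc1ccc(C[C@@H](CC(=O)OC(C)(C)C)CO)cc1OC | intermediate
7 | (4S)-4-(3,4-dimethoxybenzyl)dihydrofuran-2(3H)-one | COc1ccc(C[C@@H]2COC(=O)C2)cc1OC | intermediate
8 | 4-(benzyloxy)-3-methoxybenzyl alcohol | COc1cc(CO)ccc1OCc1ccccc1 | starting material
9 | 4-(benzyloxy)-3-methoxybenzyl bromide | COc1cc(CBr)ccc1OCc1ccccc1 | intermediate
10 | (3S,4S)-3-[4-(benzyloxy)-3-methoxybenzyl]-4-(3,4-dimethoxybenzyl)dihydrofuran-2(3H)-one | COc1ccc(C[C@@H]2COC(=O)[C@H]2Cc2ccc(OCc3ccccc3)c(OC)c2)cc1OC | intermediate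
11 | (3S,4S)-4-(3,4-dimethoxybenzyl)-3-(4-hydroxy-3-methoxybenzyl)dihydrofuran-2(3H)-one (ent-arctigenin) | COc1ccc(C[C@@H]2COC(=O)[C@H]2Cc2ccc(O)c(OC)c2)cc1OC | intermediate
12 | glycidyl methyl ether (racemic) | COCC1CO1 | starting material
13 | (3S,4S)-4-(3,4-dimethoxybenzyl)-3-[4-(2-hydroxy-3-methoxypropoxy)-3-methoxybenzyl]dihydrofuran-2(3H)-one, both carbinol epimers | COc1ccc(C[C@@H]2COC(=O)[C@H]2Cc2ccc(OCC(O)COC)c(OC)c2)cc1OC | intermediate
14 | (3S,4S)-4-(3,4-dimethoxybenzyl)-3-[3-methoxy-4-(3-methoxy-2-oxopropoxy)benzyl]dihydrofuran-2(3H)-one | COc1ccc(C[C@@H]2COC(=O)[C@H]2Cc2ccc(OCC(=O)COC)c(OC)c2)cc1OC | intermediate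
15 | allyl bromide | C=CCBr | starting material
16 | (3S,4S)-3-allyl-4-(3,4-dimethoxybenzyl)dihydrofuran-2(3H)-one | COc1ccc(C[C@@H]2COC(=O)[C@H]2CC=C)cc1OC | intermediate
17 | (3S,4S)-3-[3-(9-borabicyclo[3.3.1]nonan-9-yl)propyl]-4-(3,4-dimethoxybenzyl)dihydrofuran-2(3H)-one (not isolated) | COc1ccc(C[C@@H]2COC(=O)[C@H]2CCCB3C4CCCC3CCC4)cc1OC | intermediate
18 | (3S,4S)-4-(3,4-dimethoxybenzyl)-3-(3-hydroxypropyl)dihydrofuran-2(3H)-one | COc1ccc(C[C@@H]2COC(=O)[C@H]2CCCO)cc1OC | intermediate
19 | 3-[(3S,4S)-4-(3,4-dimethoxybenzyl)-2-oxotetrahydrofuran-3-yl]propanal | COc1ccc(C[C@@H]2COC(=O)[C@H]2CCC=O)cc1OC | intermediate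
20 | tert-butoxybis(dimethylamino)methane | CC(C)(C)OC(N(C)C)N(C)C | starting material
21 | (E)-3-(dimethylamino)-2-{[(3S,4S)-4-(3,4-dimethoxybenzyl)-2-oxotetrahydrofuran-3-yl]methyl}prop-2-enal | COc1ccc(C[C@@H]2COC(=O)[C@H]2C/C(C=O)=C\N(C)C)cc1OC | intermediate
22 | 4-aryloxy-6-methoxy-5-oxo-2-(lactonylmethyl)hex-2-enal; aryl = ring A of the first half; present as its potassium dienolate; C4 and alkene geometry undefined (not isolated) | COCC(=O)C(Oc1ccc(C[C@@H]2C(=O)OC[C@H]2Cc2ccc(OC)c(OC)c2)cc1OC)C=C(C=O)C[C@@H]1C(=O)OC[C@H]1Cc1ccc(OC)c(OC)c1 | intermediate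
23 | (3S,4S)-4-(3,4-dimethoxybenzyl)-3-{4-[5-{[(3S,4S)-4-(3,4-dimethoxybenzyl)-2-oxotetrahydrofuran-3-yl]methyl}-2-hydroxy-3-methoxyphenoxy]-3-methoxybenzyl}dihydrofuran-2(3H)-one | COc1ccc(C[C@@H]2COC(=O)[C@H]2Cc2ccc(Oc3cc(C[C@@H]4C(=O)OC[C@H]4Cc4ccc(OC)c(OC)c4)cc(OC)c3O)c(OC)c2)cc1OC | target

Total step count: 13.
Longest linear sequence: 8 steps (1, 2, 3, 5, 6, 7, 8, 13; the branch 1, 2, 3, 9, 10, 11, 12, 13 is equally long).

Steps most likely to fail

Step 13. Addition of the ketone enolate to the weakly electrophilic, α-branched vinylogous formamide may be too slow. Self-aldolisation of the ketone, expulsion of aryloxide from its enolate, or stalling at the delocalised open-chain anion could then take over.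

The fallback sets out from 7 and rejoins the route at 23. It makes the diaryl ether early, on simple aldehydes, by nucleophilic aromatic substitution.
- Commercial 3,4-dihydroxy-5-methoxybenzaldehyde is benzylated selectively at the more acidic 4-hydroxyl (BnBr, NaHCO3, DMF) to 4-(benzyloxy)-3-hydroxy-5-methoxybenzaldehyde F1.
- The phenoxide of this compound displaces fluoride from commercial 4-fluoro-3-methoxybenzaldehyde (K2CO3, DMF, 120 °C) to give 4-(benzyloxy)-3-(4-formyl-2-methoxyphenoxy)-5-methoxybenzaldehyde F2.
- NaBH4 in MeOH gives the bis(hydroxymethyl) diaryl ether F3, and PBr3 in Et2O gives the bis(bromomethyl) diaryl ether F4.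
- Two equivalents of the lithium enolate of 7 (LiN(SiMe3)2, THF, −78 °C) are alkylated by this dibromide, anti to each Cβ substituent as in step 5, giving the O-benzyl ether of the target F5.
- Hydrogenolysis (H2, 10% Pd/C) then delivers 23.

Step 12. The unhindered aldehyde may undergo self-aldol condensation, or be diverted into aminal and enamine formation at the formyl group, before C-formylation occurs.

The fallback sets out from 19 and rejoins at 21, using a Vilsmeier–Haack–Arnold formylation of a masked aldehyde.
- HC(OMe)3 and p-TsOH (cat.) in MeOH give the dimethyl acetal F6.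
- POCl3/DMF (0 → 50 °C) converts it, through the enol ether, into the 3-methoxyallylidene(dimethyl)iminium chloride F7. The temperature is kept low so that the veratryl ring is not formylated.
- Aqueous K2CO3 hydrolyses the methoxy terminus to give 21.

Step 7. Epoxide opening by the hindered guaiacol-type phenoxide may be slow. The product alkoxide may then react with more epoxide or transesterify the lactone.

The fallback sets out from 11 and rejoins at 14, bypassing 13 and step 8.
- Commercial 1-chloro-3-methoxypropan-2-ol is oxidised (Dess–Martin periodinane, CH2Cl2) to 1-chloro-3-methoxypropan-2-one F8.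
- This chloroketone alkylates 11 in a Williamson ether synthesis (K2CO3, KI (cat.), acetone, reflux) to give the ketone 14 directly.

Further compounds
F1 | step 13 | 4-(benzyloxy)-3-hydroxy-5-methoxybenzaldehyde | COc1cc(C=O)cc(O)c1OCc1ccccc1
F2 | step 13 | 4-(benzyloxy)-3-(4-formyl-2-methoxyphenoxy)-5-methoxybenzaldehyde | COc1cc(C=O)ccc1Oc1cc(C=O)cc(OC)c1OCc1ccccc1
F3 | step 13 | bis(hydroxymethyl) diaryl ether, {4-(benzyloxy)-3-[4-(hydroxymethyl)-2-methoxyphenoxy]-5-methoxyphenyl}methanol | COc1cc(CO)ccc1Oc1cc(CO)cc(OC)c1OCc1ccccc1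
F4 | step 13 | bis(bromomethyl) diaryl ether, 2-(benzyloxy)-5-(bromomethyl)-1-[4-(bromomethyl)-2-methoxyphenoxy]-3-methoxybenzene | COc1cc(CBr)ccc1Oc1cc(CBr)cc(OC)c1OCc1ccccc1
F5 | step 13 | O-benzyl ether of the target (benzyl on the ring B C4 oxygen) | COc1ccc(C[C@@H]2COC(=O)[C@H]2Cc2ccc(Oc3cc(C[C@@H]4C(=O)OC[C@H]4Cc4ccc(OC)c(OC)c4)cc(OC)c3OCc5ccccc5)c(OC)c2)cc1OC
F6 | step 12 | dimethyl acetal, (3S,4S)-4-(3,4-dimethoxybenzyl)-3-(3,3-dimethoxypropyl)dihydrofuran-2(3H)-one | COc1ccc(C[C@@H]2COC(=O)[C@H]2CCC(OC)OC)cc1OC
F7 | step 12 | 3-methoxyallylidene(dimethyl)iminium chloride carrying the lactonylmethyl group at C2 | COc1ccc(C[C@@H]2COC(=O)[C@H]2CC(=COC)C=[N+](C)C)cc1OC.[Cl-]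
F8 | step 7 | 1-chloro-3-methoxypropan-2-one | COCC(=O)CCl
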